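(Readings and results are calculated on assumed constants.)

The slowness of the teal run's first moments was where I began: the readings put the fall of substrate at 5.26 mM/min up to the first reading, against 18.7 mM/min between the second and third.

| flask | substrate | coupling partner | free catalyst | product | time |
|---|---|---|---|---|---|
| teal | 120 mM | 240 mM | 9.60 mM |  |  |
| green | 120 mM | 240 mM | 9.60 mM | 36.0 mM |  |
| red | 360 mM | 720 mM | 9.60 mM |  | 4.2 min |

| teal run: time / min | teal run: [substrate] / mM | green run: time / min | green run: [substrate] / mM |
|---|---|---|---|
| 0.19 | 119.0 | 0.19 | 118.7 |
| 0.57 | 112.8 | 0.57 | 113.2 |
| 1.1 | 102.9 | 1.1 | 102.7 |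
| 1.7 | 92.2 | 1.7 | 91.4 |
| 2.5 | 80.0 | 2.5 | 79.0 |
| 3.3 | 72.1 | 3.3 | 71.7 |
| 4.2 | 64.6 | 4.2 | 64.4 |

(scatter of a reading: 0.6 mM)

- substrate in the red run at 4.2 min, as a share of the substrate charged

- Overall: substrate + coupling partner -> product, with free catalyst as catalyst.
- Constant volume, constant temperature.
- "The second partner" is coupling partner.

The green run, charged with product, ended at 64.4 mM against 64.6 mM for the teal run, a gap within the scatter. I then drew the teal curve as a working strength of the catalyst, my own reading: slope divided by substrate times coupling partner. Read off these scattered slopes, that strength started at 0.183 /M/min, stood at 0.836 /M/min near 1.7 min, and was lower than that, 0.654 /M/min, near 3.3 min. So, as these readings go, the knee, where gain in strength gave way to loss, lay somewhere before 3.3 min in the teal run.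

Coupling partner stays ahead of substrate by a fixed gap, so the strength summed over time comes straight from one reading:

exposure = ln[(coupling partner ÷ its charge) ÷ (substrate ÷ its charge)] ÷ gap

The teal run at 4.2 min gave 2.97 /M of exposure, the time-sum of working strength.

The red run was charged with the same 9.60 mM of free catalyst as the teal run, so I committed to the same exposure at 4.2 min, though the teal and green charges cannot show the orders. With the red gap of 0.360 M, the ratio in the brackets becomes 2.92, and:

share left = gap ÷ (ratio × coupling partner charge − substrate charge) = 20.7 %

The forecast differed from my reckoning, at 80 %: “The red run has the same catalyst, so it should be capped near the same absolute rate, not the same fractional one.”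

The red run gave 19.2 %, which is 61 percentage points below the forecast.

    2 active catalyst ⇌ catalyst dimer, settled at all times (111.0 /M)
    active catalyst + substrate + coupling partner → product + active catalyst (224.4 /M²/min)
    active catalyst → spent catalyst (0.4302 /min)
    free catalyst + coupling partner → active catalyst + coupling partner (7.320 /M/min)

The slowness of the step from free catalyst to active catalyst makes no real difference to that red share. Read backward, the red share gives an exposure of 3.15 /M, beside 2.97 /M from the teal run and 2.99 /M from the last reading of the green run.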